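**Assumptions.** Magnone B is taken as the open-chain γ-hydroxy ketone in the SMILES: 2,3-trans, 3,4-cis, i.e. (3R,4R,5S) in oxolane numbering. "Commercially available" means catalogue chemicals. This route is a paper proposal and has not been run.

## Retrosynthetic overview

1. Magnone B ⇐ acid hydrolysis of bicyclic enol ether 11; the cis ring fusion forces the CH2OH/aroyl cis relationship, and this ring is opened last.
2. 11 ⇐ (new) MgI2-catalysed iodide-relay Cloke–Wilson ring expansion of bridgehead-aroyl cyclopropane 10, which forms the CH2–O bond.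
3. 10 ⇐ Au-catalysed alkyne oxidation / intramolecular cyclopropanation of 1,6-enyne 8, forming the oxolane ring and the cyclopropane together.
4. 8 ⇐ Sonogashira (4-iodoveratrole) and Williamson (propargyl bromide) on (S)-allylic alcohol 4, from vinyl Grignard addition and lipase resolution.
5. Ring order: oxolane (with fused cyclopropane) → cyclopropane expanded to a dihydrofuran → dihydrofuran hydrolysed open.

## Route

**Step 1**
Reactants: 1, 3,4,5-trimethoxybenzaldehyde; 2, vinylmagnesium bromide
Product: 3, (±)-1-(3,4,5-trimethoxyphenyl)prop-2-en-1-ol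
Conditions: THF, −78 → 0 °C; sat. NH4Cl; Et3N-deactivated SiO2
Reagents that add atoms: vinylmagnesium bromide, C=C[Mg]Br
Why: Grignard 1,2-addition to an aryl aldehyde; no stereocontrol is needed because the racemate is resolved in Step 2.

**Step 2**
Reactants: 3, racemic allylic alcohol
Product: 4, (S)-1-(3,4,5-trimethoxyphenyl)prop-2-en-1-ol
Conditions: Novozym 435 (CAL-B), vinyl acetate (3 equiv), MTBE, 30 °C, to ca. 55% conversion; chromatographic removal of the (R)-acetate
Reagents that add atoms: none (vinyl acetate acylates only the discarded (R)-enantiomer)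
Why: Lipase kinetic resolution following the Kazlauskas rule (aryl large, vinyl medium): the (R)-alcohol is acetylated and the (S)-alcohol is recovered, which fixes the future C-aryl stereocentre.

**Step 3**
Reactants: 4; 5, propargyl bromide
Product: 6, 1,2,3-trimethoxy-5-[(1S)-1-(prop-2-yn-1-yloxy)prop-2-en-1-yl]benzene
Conditions: NaH, Bu4NI (cat.), THF, 0 °C → rt
Reagents that add atoms: propargyl bromide, C#CCBr
Why: Williamson etherification at oxygen; the stereocentre is not involved, so configuration is retained.

**Step 4**
Reactants: 6; 7, 4-iodo-1,2-dimethoxybenzene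
Product: 8, 5-[(1S)-1-{[3-(3,4-dimethoxyphenyl)prop-2-yn-1-yl]oxy}prop-2-en-1-yl]-1,2,3-trimethoxybenzene (1,6-enyne)
Conditions: Pd(PPh3)2Cl2 (2 mol%), CuI (4 mol%), Et3N/THF, rt
Reagents that add atoms: 4-iodo-1,2-dimethoxybenzene, COc1ccc(I)cc1OC
Why: Sonogashira coupling of the terminal alkyne under mild base; the vinyl and allylic ether groups are spectators.

**Step 5**
Reactants: 8; 9, 8-methylquinoline N-oxide
Product: 10, (3,4-dimethoxyphenyl)[(1S,4S,5S)-4-(3,4,5-trimethoxyphenyl)-3-oxabicyclo[3.1.0]hexan-1-yl]methanone
Conditions: IPrAuNTf2 (5 mol%), 9 (2 equiv, slow addition), 4 Å MS, DCE, rt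
Reagents that add atoms: 8-methylquinoline N-oxide (delivers O), Cc1cccc2ccc[n+]([O-])c12
Why: Gold-catalysed alkyne oxidation / intramolecular cyclopropanation of a 1,6-enyne: the N-oxide attacks the aryl-bearing alkyne carbon (distal to the propargylic oxygen), and the resulting α-oxo gold carbene cyclopropanates the vinyl group through the exo transition state with the aryl group anti to the new cyclopropane, setting C1 and C5 relative to C4.

**Step 6**
Reactants: 10
Product: 11, (1S,6aR)-4-(3,4-dimethoxyphenyl)-1-(3,4,5-trimethoxyphenyl)-6,6a-dihydro-1H,3H-furo[3,4-c]furan (bicyclic cyclic enol ether)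
Conditions: MgI2 (30 mol%), 4 Å MS, anhydrous THF, 50 °C; filter through basic Al2O3 and use directly
Reagents that add atoms: none (isomerisation)
Why: Proposed new method: Lewis-acid/iodide relay Cloke–Wilson ring expansion of a cyclopropyl aryl ketone that has no donor group. Mg2+ activates the aroyl C=O and iodide opens the cyclopropane by SN2 at the unhindered CH2 (C6), giving a magnesium enolate and a primary iodide; 3-exo C-alkylation only regenerates 10, whereas 5-exo-tet O-alkylation is strain-releasing and effectively irreversible, so material funnels to 11 with the ring-fusion CH untouched. Closest known reactions: thermal or DABCO-catalysed Cloke–Wilson rearrangement of activated cyclopropanes, MgI2 ring expansion of spirocyclopropyl oxindoles, and TMSI homoconjugate opening of cyclopropyl ketones.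

**Step 7**
Reactants: 11; water
Product: 12, Magnone B, (3,4-dimethoxyphenyl)[(3R,4R,5S)-4-(hydroxymethyl)-5-(3,4,5-trimethoxyphenyl)oxolan-3-yl]methanone
Conditions: PPTS (10 mol%), THF/H2O 10:1, 0 °C → rt; NaHCO3 quench
Reagents that add atoms: water, O
Why: Acid-catalysed enol ether hydrolysis: C-protonation of the bicyclic enol ether can only give the cis-fused aryl oxocarbenium ion, and hydration followed by hemiketal opening releases the γ-hydroxy ketone with the aroyl group cis to CH2OH, setting the last stereocentre (C3, R) under kinetic control.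

## Compound list

1 | 3,4,5-trimethoxybenzaldehyde | COc1cc(C=O)cc(OC)c1OC | starting material
2 | vinylmagnesium bromide | C=C[Mg]Br | starting material
3 | (±)-1-(3,4,5-trimethoxyphenyl)prop-2-en-1-ol | C=CC(O)c1cc(OC)c(OC)c(OC)c1 | intermediate
4 | (S)-1-(3,4,5-trimethoxyphenyl)prop-2-en-1-ol | C=C[C@H](O)c1cc(OC)c(OC)c(OC)c1 | intermediate
5 | propargyl bromide | C#CCBr | starting material
6 | 1,2,3-trimethoxy-5-[(1S)-1-(prop-2-yn-1-yloxy)prop-2-en-1-yl]benzene | C=C[C@H](OCC#C)c1cc(OC)c(OC)c(OC)c1 | intermediate
7 | 4-iodo-1,2-dimethoxybenzene | COc1ccc(I)cc1OC | starting material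
8 | 5-[(1S)-1-{[3-(3,4-dimethoxyphenyl)prop-2-yn-1-yl]oxy}prop-2-en-1-yl]-1,2,3-trimethoxybenzene | C=C[C@H](OCC#Cc1ccc(OC)c(OC)c1)c1cc(OC)c(OC)c(OC)c1 | intermediate
9 | 8-methylquinoline N-oxide | Cc1cccc2ccc[n+]([O-])c12 | starting material (oxidant)
10 | (3,4-dimethoxyphenyl)[(1S,4S,5S)-4-(3,4,5-trimethoxyphenyl)-3-oxabicyclo[3.1.0]hexan-1-yl]methanone | COc1ccc(C(=O)[C@@]23C[C@@H]2[C@@H](c2cc(OC)c(OC)c(OC)c2)OC3)cc1OC | intermediate
11 | (1S,6aR)-4-(3,4-dimethoxyphenyl)-1-(3,4,5-trimethoxyphenyl)-6,6a-dihydro-1H,3H-furo[3,4-c]furan | COc1ccc(C2=C3CO[C@H](c4cc(OC)c(OC)c(OC)c4)[C@H]3CO2)cc1OC | intermediate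
12 | Magnone B | COc1ccc(C(=O)[C@H]2CO[C@H](c3cc(OC)c(OC)c(OC)c3)[C@H]2CO)cc1OC | target

## Summary

Total steps: 7. Longest linear sequence: 7 (fully linear from 1).

Three steps most likely to fail:

1. **Step 6 (proposed new method).** Risks are no ring opening, β-alkoxide loss from the magnesium enolate (retro-oxa-Michael), or Lewis-acid ionisation of the benzylic, cyclopropylcarbinyl C–O bond. Fallback using known chemistry from enyne 8:
   - Pd(OAc)2/B2pin2/MeOH borylative enyne cyclisation to the 3-(borylmethyl)-4-benzylidene oxolane;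
   - NaBO3 oxidation to the CH2OH;
   - 9-BBN hydroboration/oxidation of the exocyclic benzylidene, with H delivered anti to the C3 substituent to give 3,4-cis;
   - MnO2 oxidation of the benzylic alcohol to Magnone B.
2. **Step 5 (Au oxidation/cyclopropanation).** Risks are 1,2-H shift of the carbene to a β-alkoxy enone, Friedel–Crafts attack by the trimethoxyphenyl ring, and modest exo/endo selectivity. Fallback avoiding carbenes: O-alkylate 4 with 2-(bromomethyl)-1-(3,4-dimethoxyphenyl)prop-2-en-1-one, ring-closing metathesis (Grubbs II) to the 4-aroyl-2-aryl-2,5-dihydrofuran, then Corey–Chaykovsky cyclopropanation (Me3S(O)I/NaH) anti to the aryl group to reach 10.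
3. **Step 2 (lipase resolution).** Selectivity on the bulky 3,4,5-trimethoxyphenyl carbinol is unproven and yield is capped at 50%. Fallback: Ir/phosphoramidite-catalysed asymmetric allylic etherification of methyl (E)-3,4,5-trimethoxycinnamyl carbonate with 3-(3,4-dimethoxyphenyl)prop-2-yn-1-ol, giving 8 directly. I could not recall with confidence which ligand enantiomer gives (S), so the ligand would be chosen by checking the product configuration.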